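How much left-handed product stands after 1.5 h as the free catalyst goes from 0.060 mM to 1.0 mM, and does more catalyst keep paying?

| flask | left-handed substrate | right-handed substrate | reagent | free catalyst | remark | time |
|---|---|---|---|---|---|---|
| Friday's | 0.15 M | 0.15 M | 0.40 M (fed, over 3.0 min) | 0.060 mM | run made earlier |  |
| eta | 0.10 M | 0.10 M | 0.400 M (fed, over 3.0 min) | 0.060 mM |  | 1.5 h |
| theta | 0.10 M | 0.10 M | 0.400 M (fed, over 3.0 min) | 0.12 mM |  | 1.5 h |
| beta | 0.10 M | 0.10 M | 0.400 M (fed, over 3.0 min) | 0.25 mM |  | 1.5 h |
| zeta | 0.10 M | 0.10 M | 0.400 M (fed, over 3.0 min) | 0.50 mM |  | 1.5 h |
| delta | 0.10 M | 0.10 M | 0.400 M (fed, over 3.0 min) | 1.0 mM |  | 1.5 h |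

- Friday's (time / min: left-handed product / %): 4.00: 3.4; 6.00: 6.3; 10.0: 8.0; 15.0: 12.3; 25.0: 13.5; 40.0: 15.9; 50.0: 17.3

(scatter of a reading: 0.5 percentage points)

1. amount of left-handed product at the end, in percent of the left-handed substrate and right-handed substrate together charged for eta, theta, beta, zeta, delta, in this order
2. the shape of the row from first to last (hardly changes / rises, then falls / falls all the way / rises all the way / falls, then rises)

- free catalyst is single-handed; left-handed substrate and right-handed substrate are mirror images of each other, charged as a racemate, each of them at the stated concentration
- "hardly changes" means that all values lie within two and a half points (for a concentration: within two and a half percent of the largest)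
- no earlier run changes the charge of free catalyst; that part of a forecast is a guess

Friday's run slows early: the first 6.00 min give 6.3% of left-handed product, the last 10.0 min give 1.4 percentage points. The rate has dropped to 13.3% of its opening value, less than the 65.4% of left-handed substrate remaining if I count what became product. So I read the slowing as a free catalyst that dies, and I assume its death ignores the substrate, so that the percentage carries over to a smaller charge.

The bench rule says twice the catalyst gives twice the product. For delta it promises 288% of the charge. But left-handed substrate is half of the charge, so if this is a plain kinetic resolution, the rule ends near 0.173 mM, which is 2.89 times Friday's loading.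

To join the two ends, I let each portion of catalyst remove a fixed fraction of the left-handed substrate present. The logarithm of left-handed substrate charged over left-handed substrate left, divided by the catalyst charged, comes from Friday's last reading to 7.08 /mM; this is the burn-out dose. Product is then half the charge times one minus the exponential of minus dose times loading. My row reads 17.3%, 28.6%, 41.5%, 48.5%, 50.0%. Friday's curve is still climbing, so I read the dose a little short.

The forecast gives 24%, 32%, 40%, 45%, 47%, and says the row rises all the way: “more catalyst raises the yield, flattening toward 50%”. For eta the forecast stands above mine.

    reagent + free catalyst + left-handed substrate → free catalyst + left-handed product (k = 1500 /M²/min)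
    reagent + free catalyst + right-handed substrate → free catalyst + right-handed product (k = 51.0 /M²/min)
    left-handed substrate ⇌ right-handed substrate (k = 0.0310 /min)
    reagent + free catalyst → spent catalyst (k = 0.190 /M/min)
    2 reagent → self-condensation product (k = 0.0620 /M/min)

The flask gives 18.5%, 31.9%, 50.1%, 66.4%, 76.4%, so the row rises all the way. In delta, left-handed product passes the half charged as left-handed substrate, while 18% of the right-handed substrate remains and right-handed product stands at 7.47%. The burn-out dose gives 28.6% for theta, where the flask holds 31.9%, and 50.0% for delta, where it holds 76.4%.

(The data stem from a simulated flask from invented constants, noise included.)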